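In a one-step world substrate simply becomes ring: the fraction a of the charge left decays at one rate k, and the ring ends holding the charge. The two earlier runs end far below that, at 30.4% and 11.2% of ring, so keep the decay and ask what else takes the substrate and the ring.

| flask | substrate | remark | time |
|---|---|---|---|
| east | 0.035 M | run made earlier |  |
| south-west | 0.64 M | run made earlier |  |
| Sunday's | 0.60 M |  | 30 min |
| Thursday's | 0.060 M |  | 30 min |
| Monday's | 0.80 M |  | 30 min |
| Friday's | 0.20 M |  | 30 min |
| Tuesday's | 0.30 M |  | 30 min |

| run | time / min | ring / % | substrate / % |
|---|---|---|---|
| east | 5.00 | 49.8 | 16.4 |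
| east | 10.0 | 42.4 | 3.0 |
| east | 15.0 | 35.1 | 0.2 |
| east | 20.0 | 32.1 | 0.4 |
| east | 25.0 | 30.9 | 0 |
| east | 30.0 | 30.4 | 0.5 |
| south-west | 2.00 | 19.1 | 12.5 |
| south-west | 6.00 | 17.4 | 1.5 |
| south-west | 10.0 | 14.6 | 0 |
| south-west | 15.0 | 11.1 | 0.2 |
| south-west | 25.0 | 10.3 | 0 |
| south-west | 30.0 | 11.2 | 0.1 |

(standard deviation of a reading: 0.5 percentage points)

* the flasks by amount of ring, in percent of the substrate charged, highest first, at 30 min (Sunday's / Thursday's / Monday's / Friday's / Tuesday's)
* the amount of ring, in percent of the substrate charged of the flask you put first, at 30 min
* the amount of ring, in percent of the substrate charged of the flask you put last, at 30 min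



Read k from the tail of the east run, where a is small: 0.340 /min, a half-life of 2.04 min, short against 30 min. At that k the south-west run should keep 50.7% after 2.00 min, but it reads less, 12.5%, so add a second path going with a squared, and let g be its rate over the ring path's rate at the start. The integrated law turns that reading into g = 6.20. Take g as proportional to the charge, with 9.68 /M, the start ratio per unit of charge.

The ring's part of the rate, its instantaneous selectivity, is one over one plus g times a. In the south-west run that is 13.9% at the start and 24.4% with half the charge left, so the ring's part grows as a falls. Averaged over a, it gives the mean share: the logarithm of one plus g, over g, here 31.9%.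

The ring then falls further in the south-west run, from 17.4% at 6.00 min to 11.2% at 30.0 min, with substrate reading 0.1% at the end. Freeze that as a kept share, read from the east run as 35.3%. Applied to the south-west run it gives 11.2% against the 11.2% read there.

So I reckon 27.8% for Thursday's and 9.88% for Monday's, with ring falling as the charge rises. The forecast, holding that “dilution favours the ring”, gives Thursday's > Friday's > Tuesday's > Sunday's > Monday's, with 25% (22.5% to 27.5%) for Thursday's, below mine, and 9.8% (8.5% to 10.8%) for Monday's.

    substrate → ring (k = 0.320 /min)
    2 substrate → open dimer (k = 1.30 /M/min)
    substrate + open dimer → open trimer (k = 1.00 /M/min)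
    substrate + ring → side product (k = 0.00440 /M/min)
    ring ⇌ isomer of the product (K = 1.90, k = 0.140 /min)

At 30 min the flasks stand as Thursday's > Friday's > Tuesday's > Sunday's > Monday's, Thursday's at 28.0% and Monday's at 8.94%. In Thursday's flask the ring and the isomer of the product together hold 80.6% of the charge, where the mean share from 9.68 /M gives 78.8%. On the neighbour flask, Thursday's with 0.24 M of substrate, 9.68 /M gives g = 2.32 and, with the kept share, 18.2% of ring, and that flask stood at 18.1%.

(The numbers in the tables were generated by integration from invented constants; noise was put on by code.)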